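**Retrosynthetic overview**

1. Target 17 ⇐ O-debenzylation of diol 16 ⇐ LiAlH4 reduction of both esters of trans-diester 15.
2. 15 ⇐ (S)-flavanone 11 by iodine(III)-mediated oxidative ring contraction. The γ-pyranone ring is not in the target and is built only to carry C2. It expels its carbonyl carbon C4 through a 1,2-shift of the A-ring (new C3–C3a bond), which closes the dihydrofuran ring O1–C2–C3–C3a–C7a last; the expelled carbon stays as the C3 ester (later CH2OH).
3. Enabling feature: C3 of the dihydrofuran carries the arene carbon C3a and exactly one exocyclic carbon (CH2OH), next to the O1–C2(H)(aryl) unit. The target is thus a flavanone whose C4 has been pushed out of the ring, so the C2 stereocentre can relay to C3 (trans).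
4. 11 ⇐ chromone 5 + arylboronic acid 10 (Rh-catalysed asymmetric 1,4-addition sets C2); 5 ⇐ methyl dihydroferulate 1 (Fries rearrangement, enaminone annulation); 10 ⇐ 4-bromo-2,6-dimethoxyphenol 6.
5. Ring order: both benzene rings are bought; the temporary pyranone is closed in step 3; the dihydrofuran is closed in step 7.

Key step: step 7

Remark (assumption): the Rh/(S)-biaryl-bisphosphine catalyst of step 6 is taken to add the aryl group to chromone 5 with the same facial sense as to cyclic enones, giving the (2S)-flavanone. If the first run gives the antipode, the (R)-ligand is used and nothing else changes.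

**Route**

Step 1
Reactants: 1 methyl 3-(4-hydroxy-3-methoxyphenyl)propanoate
Product: 2 methyl 3-(4-acetoxy-3-methoxyphenyl)propanoate
Conditions: Ac2O, pyridine, DMAP (cat.), CH2Cl2, rt
Reagents that add atoms: acetic anhydride, CC(=O)OC(C)=O
Why: DMAP-catalysed O-acetylation of a phenol (nucleophilic acyl substitution) should be clean and installs the acyl group for the Fries rearrangement; no stereocentre is involved.

Step 2
Reactants: 2 methyl 3-(4-acetoxy-3-methoxyphenyl)propanoate
Product: 3 methyl 3-(3-acetyl-4-hydroxy-5-methoxyphenyl)propanoate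
Conditions: BF3·OEt2 (3 equiv), neat, 90 °C; then H2O/MeOH, 50 °C
Reagents that add atoms: none
Why: Lewis-acid Fries rearrangement: the para position is blocked by the side chain, so the boron phenoxide/acylium pair should deliver acetyl to the only free position ortho to the phenol oxygen, where the product is held as an O,O-chelate until hydrolytic work-up; BF3 should leave the aryl methyl ether and the methyl ester intact.

Step 3
Reactants: 3 methyl 3-(3-acetyl-4-hydroxy-5-methoxyphenyl)propanoate
Product: 5 methyl 3-(8-methoxy-4-oxo-4H-chromen-6-yl)propanoate, via enaminone 4 (not isolated)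
Conditions: DMF-DMA, toluene, 100 °C; concentrate; then 2 M HCl, CH2Cl2, 40 °C
Reagents that add atoms: N,N-dimethylformamide dimethyl acetal, COC(OC)N(C)C
Why: Condensation of the acetyl CH3 with DMF-DMA gives the enaminone, and acid then promotes addition of the phenol and loss of dimethylamine (standard enaminone route to 2,3-unsubstituted chromones), closing the temporary γ-pyranone ring.

Step 4
Reactants: 6 4-bromo-2,6-dimethoxyphenol
Product: 7 2-(benzyloxy)-5-bromo-1,3-dimethoxybenzene
Conditions: BnBr, K2CO3, DMF, 60 °C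
Reagents that add atoms: benzyl bromide, BrCc1ccccc1
Why: Williamson etherification of the phenoxide with a reactive benzylic bromide should proceed despite the two flanking methoxy groups and masks the phenol against the later iodane oxidation.

Step 5
Reactants: 7 2-(benzyloxy)-5-bromo-1,3-dimethoxybenzene
Product: 10 [4-(benzyloxy)-3,5-dimethoxyphenyl]boronic acid, via aryllithium 8 (not isolated), via lithium aryltriisopropoxyborate 9 (not isolated)
Conditions: n-BuLi, THF, −78 °C; B(OiPr)3, −78 °C → rt; then 1 M HCl
Reagents that add atoms: triisopropyl borate, CC(C)OB(OC(C)C)OC(C)C; water, O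
Why: Bromine–lithium exchange at −78 °C is faster than any deprotonation of the benzyl ether, and borate trapping followed by acidic hydrolysis is the standard route to an arylboronic acid.

Step 6
Reactants: 5 methyl 3-(8-methoxy-4-oxo-4H-chromen-6-yl)propanoate; 10 [4-(benzyloxy)-3,5-dimethoxyphenyl]boronic acid
Product: 11 methyl 3-[(2S)-2-[4-(benzyloxy)-3,5-dimethoxyphenyl]-8-methoxy-4-oxo-3,4-dihydro-2H-chromen-6-yl]propanoate
Conditions: [Rh(OH)(cod)]2 (2.5 mol %), (S)-MeO-F12-BIPHEP [(S)-6,6'-dimethoxybiphenyl-2,2'-diylbis(bis(3,4,5-trifluorophenyl)phosphine)] (5.5 mol %), 10 (2 equiv), toluene/H2O, 30 °C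
Reagents that add atoms: none
Why: Rh(I)-catalysed asymmetric 1,4-addition of an arylboronic acid to a chromone (Hayashi–Miyaura reaction): the aryl–Rh species should add to C2 on the enantioface selected by the (S)-ligand (catalyst control sets C2 as S), and the electron-poor bisphosphine allows base-free, mild conditions under which the flavanone should not open to the chalcone and racemise.

Step 7
Reactants: 11 methyl 3-[(2S)-2-[4-(benzyloxy)-3,5-dimethoxyphenyl]-8-methoxy-4-oxo-3,4-dihydro-2H-chromen-6-yl]propanoate
Product: 15 methyl (2S,3S)-2-[4-(benzyloxy)-3,5-dimethoxyphenyl]-7-methoxy-5-(3-methoxy-3-oxopropyl)-2,3-dihydro-1-benzofuran-3-carboxylate (2,3-trans), via enol ether 12 (not isolated), via iodane ketal 13 (not isolated), via orthoester 14 (not isolated)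
Conditions: PhI(OAc)2 (1.2 equiv), conc. H2SO4 (1 equiv), HC(OMe)3, rt; then aq. NaHCO3
Reagents that add atoms: trimethyl orthoformate, COC(OC)OC; water, O
Why: Acid and orthoformate convert the ketone into enol ether 12, which the iodane attacks at C3 on the face anti to the pseudo-equatorial 2-aryl group while methanol caps C4 as ketal 13; the arene carbon C4a, antiperiplanar to the equatorial C3–I bond, then shifts from C4 to C3 as iodobenzene leaves, and the resulting dimethoxycarbenium ion is collected as orthoester 14 and hydrolysed to ester 15 on work-up. The closest known reaction type is the hypervalent-iodine (or thallium(III)) oxidative ring contraction of flavanones in trimethyl orthoformate to methyl trans-2-aryl-2,3-dihydrobenzofuran-3-carboxylates, which is known to keep the configuration at C2. The dihydrofuran ring is closed by ring contraction, that is a 1,2-aryl shift through a bridged phenonium-type transition state (C3–C3a bond made, C4–C4a bond broken), not by an exo or endo cyclisation. C2 is carried over untouched from 11, and C3 is set by substrate control, since anti iodination followed by invertive migration should place the ester trans to the aryl group, giving (2S,3S). The step needs the A-ring shift to win over the 2→3 shift of the B-ring and over loss of H-3 to the flavone; this is secured by the ketal at C4 (a dialkoxycarbenium ion develops only on A-ring migration), by the ring oxygen O1 ortho to the migrating carbon, by the trans-diequatorial conformation of 13, and by the two methoxy groups that twist the 4-benzyloxy group of the B-ring out of conjugation and lower its migratory aptitude.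

Step 8
Reactants: 15 methyl (2S,3S)-2-[4-(benzyloxy)-3,5-dimethoxyphenyl]-7-methoxy-5-(3-methoxy-3-oxopropyl)-2,3-dihydro-1-benzofuran-3-carboxylate
Product: 16 3-[(2S,3R)-2-[4-(benzyloxy)-3,5-dimethoxyphenyl]-3-(hydroxymethyl)-7-methoxy-2,3-dihydro-1-benzofuran-5-yl]propan-1-ol
Conditions: LiAlH4 (2.5 equiv), THF, 0 °C → rt; then H2O/aq. NaOH work-up
Reagents that add atoms: none
Why: Hydride reduction of both methyl esters to primary alcohols should be faster than enolisation at C3, which in any case already holds the thermodynamically preferred trans arrangement; the descriptor at C3 changes from S to R only through CIP priorities.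

Step 9
Reactants: 16 3-[(2S,3R)-2-[4-(benzyloxy)-3,5-dimethoxyphenyl]-3-(hydroxymethyl)-7-methoxy-2,3-dihydro-1-benzofuran-5-yl]propan-1-ol
Product: 17 4-[(2S,3R)-3-(hydroxymethyl)-5-(3-hydroxypropyl)-7-methoxy-2,3-dihydro-1-benzofuran-2-yl]-2,6-dimethoxyphenol
Conditions: H2 (1 atm), 10% Pd/C, EtOAc/MeOH, rt, stopped after one equivalent of H2
Reagents that add atoms: none
Why: Catalytic hydrogenolysis of the aryl benzyl ether under neutral conditions should be much faster than cleavage of the cyclic secondary benzylic C2–O1 bond, so the phenol is released without touching either stereocentre.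

**Compound list**

1 | methyl 3-(4-hydroxy-3-methoxyphenyl)propanoate (methyl dihydroferulate) | COC(=O)CCc1ccc(O)c(OC)c1 | starting material
2 | methyl 3-(4-acetoxy-3-methoxyphenyl)propanoate | COC(=O)CCc1ccc(OC(C)=O)c(OC)c1 | intermediate
3 | methyl 3-(3-acetyl-4-hydroxy-5-methoxyphenyl)propanoate | COC(=O)CCc1cc(OC)c(O)c(C(C)=O)c1 | intermediate
4 | methyl 3-[3-[(E)-3-(dimethylamino)prop-2-enoyl]-4-hydroxy-5-methoxyphenyl]propanoate (enaminone) | COC(=O)CCc1cc(OC)c(O)c(C(=O)/C=C/N(C)C)c1 | intermediate (not isolated)
5 | methyl 3-(8-methoxy-4-oxo-4H-chromen-6-yl)propanoate | COC(=O)CCc1cc(OC)c2occc(=O)c2c1 | intermediate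
6 | 4-bromo-2,6-dimethoxyphenol | COc1cc(Br)cc(OC)c1O | starting material
7 | 2-(benzyloxy)-5-bromo-1,3-dimethoxybenzene | COc1cc(Br)cc(OC)c1OCc1ccccc1 | intermediate
8 | [4-(benzyloxy)-3,5-dimethoxyphenyl]lithium | [Li]c1cc(OC)c(OCc2ccccc2)c(OC)c1 | intermediate (not isolated)
9 | lithium [4-(benzyloxy)-3,5-dimethoxyphenyl]tri(propan-2-yloxy)borate | [Li+].CC(C)O[B-](OC(C)C)(OC(C)C)c1cc(OC)c(OCc2ccccc2)c(OC)c1 | intermediate (not isolated)
10 | [4-(benzyloxy)-3,5-dimethoxyphenyl]boronic acid | COc1cc(B(O)O)cc(OC)c1OCc1ccccc1 | intermediate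
11 | methyl 3-[(2S)-2-[4-(benzyloxy)-3,5-dimethoxyphenyl]-8-methoxy-4-oxo-3,4-dihydro-2H-chromen-6-yl]propanoate ((S)-flavanone) | O=C1C[C@@H](c2cc(OC)c(OCc3ccccc3)c(OC)c2)Oc2c(OC)cc(CCC(=O)OC)cc12 | intermediate
12 | methyl 3-[(2S)-2-[4-(benzyloxy)-3,5-dimethoxyphenyl]-4,8-dimethoxy-2H-chromen-6-yl]propanoate (enol ether) | COC1=C[C@@H](c2cc(OC)c(OCc3ccccc3)c(OC)c2)Oc2c(OC)cc(CCC(=O)OC)cc12 | intermediate (not isolated)
13 | methyl 3-[(2R,3R)-3-[acetoxy(phenyl)-λ3-iodanyl]-2-[4-(benzyloxy)-3,5-dimethoxyphenyl]-4,4,8-trimethoxy-3,4-dihydro-2H-chromen-6-yl]propanoate (iodine trans to the 2-aryl group; C2 unchanged in space, its descriptor changes only by CIP priority) | COC1(OC)[C@H](I(OC(C)=O)c2ccccc2)[C@@H](c2cc(OC)c(OCc3ccccc3)c(OC)c2)Oc2c(OC)cc(CCC(=O)OC)cc12 | intermediate (not isolated)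
14 | methyl 3-[(2S,3S)-2-[4-(benzyloxy)-3,5-dimethoxyphenyl]-7-methoxy-3-(trimethoxymethyl)-2,3-dihydro-1-benzofuran-5-yl]propanoate (trans orthoester) | COc1cc([C@H]2Oc3c(OC)cc(CCC(=O)OC)cc3[C@@H]2C(OC)(OC)OC)cc(OC)c1OCc1ccccc1 | intermediate (not isolated)
15 | methyl (2S,3S)-2-[4-(benzyloxy)-3,5-dimethoxyphenyl]-7-methoxy-5-(3-methoxy-3-oxopropyl)-2,3-dihydro-1-benzofuran-3-carboxylate (2,3-trans) | COc1cc([C@H]2Oc3c(OC)cc(CCC(=O)OC)cc3[C@@H]2C(=O)OC)cc(OC)c1OCc1ccccc1 | intermediate
16 | 3-[(2S,3R)-2-[4-(benzyloxy)-3,5-dimethoxyphenyl]-3-(hydroxymethyl)-7-methoxy-2,3-dihydro-1-benzofuran-5-yl]propan-1-ol (2,3-trans) | COc1cc([C@H]2Oc3c(OC)cc(CCCO)cc3[C@@H]2CO)cc(OC)c1OCc1ccccc1 | intermediate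
17 | 4-[(2S,3R)-3-(hydroxymethyl)-5-(3-hydroxypropyl)-7-methoxy-2,3-dihydro-1-benzofuran-2-yl]-2,6-dimethoxyphenol (2,3-trans) | COc1cc([C@H]2Oc3c(OC)cc(CCCO)cc3[C@@H]2CO)cc(OC)c1O | target

**Step count and risks**

Total step count: 9. Longest linear sequence: 7 steps (1, 2, 3, 6, 7, 8, 9).

Steps most likely to fail:

1. Step 7 (oxidative ring contraction). What may go wrong: loss of H-3 from the iodane (dehydrogenation to the flavone), a competing 2→3 shift of the B-ring, oxidation of the trioxygenated arenes by the iodane, or acid-induced opening of the pyranone before ketalisation with erosion of the C2 configuration. The fallback forms the same ring by C2–C3 bond formation instead of ring contraction; it sets out from ketone 3 and comes back to the route at diester 15. Aryllithium 8 (made from 7 as in step 5) would be quenched with paraformaldehyde to give [4-(benzyloxy)-3,5-dimethoxyphenyl]methanol F1. Mitsunobu etherification of phenol 3 with F1 (PPh3, DIAD, THF) should give the aryl benzyl ether ketone F2. Thallium(III) nitrate in MeOH/HC(OMe)3 (oxidative 1,2-aryl shift of an aryl methyl ketone) should convert F2 into the methyl arylacetate F3. Diazo transfer (p-ABSA, DBU, MeCN) should give the aryldiazoacetate F4. Intramolecular Rh(II)-carbenoid insertion into the ArO–CH2–aryl C–H bond (Rh2(S-PTTL)4 or its enantiomer, whichever delivers 2S, toluene, −60 °C) should give the cis-(2S,3R) diester F5. NaOMe in MeOH should then epimerise C3 to the trans-(2S,3S) diester 15.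

2. Step 6 (asymmetric 1,4-addition). What may go wrong: incomplete enantioface discrimination on this 8-methoxychromone, retro-oxa-Michael opening of the product in the aqueous medium (racemisation through the chalcone), or protodeboronation of the electron-rich boronic acid. The fallback replaces the asymmetric addition by condensation, cyclisation and kinetic resolution; it sets out from ketone 3 and comes back at flavanone 11. Claisen–Schmidt condensation of 3 with commercially available 4-(benzyloxy)-3,5-dimethoxybenzaldehyde (pyrrolidine, MeOH, 50 °C) should give the 2'-hydroxychalcone F6. NaOAc in refluxing EtOH should cyclise it to the racemic flavanone F7. Kinetic resolution by asymmetric transfer hydrogenation (Rh(III)– or Ru(II)–TsDPEN catalyst, HCO2H/Et3N, enantiomer chosen so that the (2R)-ketone is reduced) should convert the unwanted enantiomer into the cis-(2R,4R)-flavan-4-ol F8 and leave (S)-flavanone 11, separable by chromatography.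

3. Step 2 (Fries rearrangement). What may go wrong: acyl transfer to the position para to the methoxy group instead of ortho to the phenol oxygen, Lewis-acid demethylation, or ionisation of the side-chain ester with ring closure onto the arene. The fallback uses halogenation and cross-coupling instead of acyl migration; it sets out from phenol 1 and comes back at ketone 3. Bromination ortho to the hydroxyl group (NBS, MeCN, 0 °C) should give methyl 3-(3-bromo-4-hydroxy-5-methoxyphenyl)propanoate F9. Stille coupling with tributyl(1-ethoxyvinyl)stannane (PdCl2(PPh3)2, toluene, 100 °C) should give the enol ether F10. Mild acid hydrolysis (1 M HCl, THF, rt) should then give 3.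

**Further compounds**

F1 | step 7 | [4-(benzyloxy)-3,5-dimethoxyphenyl]methanol | COc1cc(CO)cc(OC)c1OCc1ccccc1
F2 | step 7 | methyl 3-[3-acetyl-4-[[4-(benzyloxy)-3,5-dimethoxyphenyl]methoxy]-5-methoxyphenyl]propanoate | COC(=O)CCc1cc(OC)c(OCc2cc(OC)c(OCc3ccccc3)c(OC)c2)c(C(C)=O)c1
F3 | step 7 | methyl 3-[4-[[4-(benzyloxy)-3,5-dimethoxyphenyl]methoxy]-3-methoxy-5-(2-methoxy-2-oxoethyl)phenyl]propanoate | COC(=O)CCc1cc(OC)c(OCc2cc(OC)c(OCc3ccccc3)c(OC)c2)c(CC(=O)OC)c1
F4 | step 7 | methyl 2-[2-[[4-(benzyloxy)-3,5-dimethoxyphenyl]methoxy]-3-methoxy-5-(3-methoxy-3-oxopropyl)phenyl]-2-diazoacetate | COC(=O)CCc1cc(OC)c(OCc2cc(OC)c(OCc3ccccc3)c(OC)c2)c(C(=[N+]=[N-])C(=O)OC)c1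
F5 | step 7 | methyl (2S,3R)-2-[4-(benzyloxy)-3,5-dimethoxyphenyl]-7-methoxy-5-(3-methoxy-3-oxopropyl)-2,3-dihydro-1-benzofuran-3-carboxylate (2,3-cis) | COc1cc([C@H]2Oc3c(OC)cc(CCC(=O)OC)cc3[C@H]2C(=O)OC)cc(OC)c1OCc1ccccc1
F6 | step 6 | methyl 3-[3-[(E)-3-[4-(benzyloxy)-3,5-dimethoxyphenyl]prop-2-enoyl]-4-hydroxy-5-methoxyphenyl]propanoate (2'-hydroxychalcone) | COC(=O)CCc1cc(OC)c(O)c(C(=O)/C=C/c2cc(OC)c(OCc3ccccc3)c(OC)c2)c1
F7 | step 6 | methyl 3-[2-[4-(benzyloxy)-3,5-dimethoxyphenyl]-8-methoxy-4-oxo-3,4-dihydro-2H-chromen-6-yl]propanoate (racemic flavanone) | O=C1CC(c2cc(OC)c(OCc3ccccc3)c(OC)c2)Oc2c(OC)cc(CCC(=O)OC)cc12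
F8 | step 6 | methyl 3-[(2R,4R)-2-[4-(benzyloxy)-3,5-dimethoxyphenyl]-4-hydroxy-8-methoxy-3,4-dihydro-2H-chromen-6-yl]propanoate (2,4-cis flavan-4-ol) | O[C@@H]1C[C@H](c2cc(OC)c(OCc3ccccc3)c(OC)c2)Oc2c(OC)cc(CCC(=O)OC)cc12
F9 | step 2 | methyl 3-(3-bromo-4-hydroxy-5-methoxyphenyl)propanoate | COC(=O)CCc1cc(Br)c(O)c(OC)c1
F10 | step 2 | methyl 3-[3-(1-ethoxyethenyl)-4-hydroxy-5-methoxyphenyl]propanoate | C=C(OCC)c1cc(CCC(=O)OC)cc(OC)c1O
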